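If the two substrates stayed equal in these flasks, I reasoned, the rates of left-handed and right-handed product would keep a constant ratio, and a single ratio read from the runs would give the excess at any time.

| setting | epsilon | delta | beta | alder | birch |
|---|---|---|---|---|---|
| left-handed substrate | 36 mM | 36 mM | 72 mM | 36 mM | 36 mM |
| right-handed substrate | 36 mM | 36 mM | 72 mM | 36 mM | 36 mM |
| partner | 2.5 equiv | 2.5 equiv | 2.5 equiv | 2.50 equiv | 2.50 equiv |
| racemization catalyst | 1 mol% | 4 mol% | 2 mol% | 2 mol% | 2 mol% |
| precatalyst | 10 mol% | 10 mol% | 10 mol% | 10 mol% | 10 mol% |
| remark | run made earlier | run made earlier | run made earlier |  |  |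
| time |  |  |  | 80 min | 250 min |

| run | time / min | left-handed product / % | right-handed product / % |
|---|---|---|---|
| epsilon | 3.00 | 0.2 | 0.8 |
| epsilon | 10.0 | 1.4 | 0.1 |
| epsilon | 15.0 | 3.0 | 0.3 |
| epsilon | 25.0 | 7.6 | 0.9 |
| epsilon | 40.0 | 16.3 | 1.5 |
| epsilon | 50.0 | 22.2 | 2.4 |
| delta | 3.00 | 0.4 | 0 |
| delta | 10.0 | 1.4 | 0 |
| delta | 15.0 | 3.5 | 0.6 |
| delta | 25.0 | 7.9 | 0.2 |
| delta | 40.0 | 15.8 | 2.3 |
| delta | 50.0 | 22.3 | 2.4 |
| beta | 4.00 | 1.8 | 0 |
| beta | 8.00 | 6.4 | 0.4 |
| beta | 15.0 | 19.0 | 1.8 |
| beta | 25.0 | 36.3 | 3.6 |
| beta | 50.0 | 61.8 | 6.2 |

(standard deviation of a reading: 0.3 percentage points)

- free catalyst is single-handed; left-handed substrate and right-handed substrate are mirror images of each other, charged as a racemate, each of them at the stated concentration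
- an excess is the difference of the two amounts in percent of their sum
- an excess is below zero if the other one leads

- which one finishes higher in excess of left-handed product over right-handed product in the product ("neither" within 2 percentage points) (alder / birch / neither)
- excess of left-handed product over right-handed product in the product at the end, alder
- excess of left-handed product over right-handed product in the product at the end, birch

I read the beta table from its last row, because it went furthest. It gave 61.8% left-handed against 6.2% right-handed product. That ratio is my reading of the selectivity factor, the left-handed product formed per right-handed product from equal substrates: 9.97. It corresponds to an excess of 81.8%.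

At any moment the rate ratio should be this factor times c(left-handed substrate)/c(right-handed substrate), so the question was how that quotient drifted. Left-handed substrate was 50% of the charge, and the left-handed product in the last beta row stood above this, so right-handed substrate had passed over: a dynamic kinetic resolution. The step between the last two beta rows gave a ratio of 9.81, so I read no drift through the scatter. The last rows of epsilon and delta, at 1 mol% and 4 mol% racemization catalyst, gave 9.25 and 9.29, but each of these rests on a right-handed reading of 2.4% with a scatter of 0.3 percentage points, so I did not separate them from the beta reading. I committed to 81.8% for both alder and birch, hence neither.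

The forecast gave alder 81.5% (79% to 84%) and birch 81% (76% to 84%), with the verdict neither, holding that “the remaining substrate stays essentially racemic”. Its figures lay slightly below mine.

The flasks gave 82.0% for alder and 82.0% for birch, so the verdict was neither.

    partner + free catalyst + left-handed substrate → free catalyst + left-handed product (k = 1.78 M⁻² s⁻¹)
    partner + free catalyst + right-handed substrate → free catalyst + right-handed product (k = 0.175 M⁻² s⁻¹)
    left-handed substrate + racemization catalyst ⇌ right-handed substrate + racemization catalyst, rate k3*[racemization catalyst]*[left-handed substrate] forward; the back reaction follows from the equilibrium constant (k = 25.5 M⁻¹ s⁻¹)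
    partner + precatalyst → free catalyst + spent reagent (k = 0.00343 M⁻¹ s⁻¹)

The product ratios at the end stood at 10.1 in alder and 10.1 in birch. Birch kept its excess because the passing of left-handed substrate into right-handed substrate, both ways, left the two level, at 9.10% and 9.14% after 250 min. With that passing taken away, the excess in birch fell from 82.0% to 52.4%. I carried the factor 9.97, that is 81.8%, to the neighbour of birch charged with 5 mol% racemization catalyst, and that flask gave 82.1%.

(The data were computed for substances that don't exist.)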